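Xi plus what remains of Wu and Ji stays the whole charge in my reckoning, and one Ky goes with one Xi. Two fractions therefore describe the flask: Ky left of its own charge, and the pair Wu and Ji left of theirs.

| setting | Friday's | Monday's | Sunday's | flask |
|---|---|---|---|---|
| Wu | 0.070 M | 0.28 M | 0.14 M | 0.14 M |
| Ji | 0.070 M | 0.28 M | 0.14 M | 0.14 M |
| Ky | 0.308 M | 0.308 M | 0.308 M | 0.308 M |
| Ve | 2.8 mM | 2.8 mM | 1.4 mM | 2.8 mM |
| Ym | 2.8 mM | 2.8 mM | 2.8 mM | 2.8 mM |
| remark | run made earlier | run made earlier | run made earlier |  |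
| time |  |  |  | 1.0 h |

- Friday's (time / min: Xi / %, Wu / %): 6.00: 20, 34; 12.0: 35, 32; 30.0: 54, 27; 80.0: 77, 12
- Monday's (time / min: Xi / %, Wu / %): 10.0: 30, 38; 25.0: 37, 31; 50.0: 45, 28; 80.0: 47, 26
- Sunday's (time / min: Xi / %, Wu / %): 6.00: 15, 39; 12.0: 25, 36; 30.0: 35, 28; 80.0: 54, 19

(standard deviation of a reading: 2 percentage points)

- the Xi in the flask at 1.0 h, as a percentage of the Wu and Ji together charged
- the Wu in the flask at 1.0 h, as a percentage of the Wu and Ji together charged
- the Ji in the flask at 1.0 h, as a percentage of the Wu and Ji together charged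

My rule for the flask: Xi gained per minute equals the pace, times Ky left, times pair left. Friday and Monday share this flask's Ve and Ky charges. I replace each curve by the mean of its ends. Friday from 12.0 min to 80.0 min gives 0.0188 min⁻¹. On Monday Ky is the limiting reagent, at 0.550 of the pair, less than the pair. Monday from 10.0 min to 50.0 min gives 0.0189 min⁻¹, about the same. I carry the pace, 0.0188 min⁻¹.

Splitting Friday at 30.0 min lifts its pace to 0.0214 min⁻¹. So on Friday the mean over the long span reads lower, but I spend the pace by the same mean.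

In this flask Ky is 1.10 of the pair. I start from 32.5% Xi at 11.0 min, the mean of the Friday and Monday readings that open those spans. Pace times the remaining 49.0 min is 0.923. At 1.0 h I expect 60.8% Xi, and 19.6% each of Wu and Ji. Leave Ve and Ky alone: the pace belongs to these charges.

The forecast says 60% Xi, 19% Wu, 21% Ji: “split nearly evenly and Wu slightly lower”.

The flask gives 60.0% Xi, 19.0% Wu and 19.6% Ji.

    Ky + Ve + Ji → Ve + Xo (k = 5.94 L² mol⁻² min⁻¹)
    Ky + Ve + Wu → Ve + Xi (k = 271 L² mol⁻² min⁻¹)
    Wu + Ym ⇌ Ji + Ym, rate k3*[Ym]*[Wu] forward; the back reaction follows from the equilibrium constant (k = 117 L mol⁻¹ min⁻¹)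
    2 Ve ⇌ Ez (K = 4700 L mol⁻¹, k = 92.3 L mol⁻¹ min⁻¹)

By its forward step alone, the way back not counted and the other concentrations as charged, Wu goes to Ji with a half-life of 2.1 min, shorter than the 1.0 h. From 35.0% Xi at 15 min to 60.0%, this flask's own pace reads 0.0186 min⁻¹. The neighbour with 0.12 M of Ky reads 28.4% Xi at 1.00 h, which, counted from the start and taken in proportion to the Ky charge, is a pace of 0.0211 min⁻¹.

The numbers in the tables come from a simulation for substances that don't exist.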